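The decalin is disconnected at C4–C5 and C9–C10. Rings A (C1–C5, C10) and B (C5–C10) are built in one operation, together with gem-dimethyl C4, the trans-related centres C5 and C10, and an oxygen at C8 that later becomes the methyl of the tetrasubstituted C8=C9 alkene. This happens when a chiral Brønsted acid protonates the terminal alkene of a geranylated acetoacetate and the chain folds onto the enol carbon. The precursor is methyl (6E)-7,11-dimethyl-3-oxododeca-6,10-dienoate, cyclized as its O-silyl enol ether. The side chain is then attached by a B-alkyl Suzuki coupling and the butenolide closed by an alkyne–iodoacid coupling/lactonization.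

Key step: step 3

Remarks
- Numbering: C1–C10 form the decalin, C11 and C12 are the two CH2 groups, C13 carries CH2OH, C14 and C15 are the two CH= carbons, and C16 is the butenolide ring carbon bearing the exocyclic alkene.
- Dec = (4aS,8aS)-2,5,5,8a-tetramethyl-3,4,4a,5,6,7,8,8a-octahydronaphthalen-1-yl.
- Structure check: keto ester 4 and bicyclic enol 7 need no correction. (4aS,8aS) in 7 corresponds to (5S,10S) in the target, with H-5 and CH3-10 trans, and 6E in 4 is the geranyl geometry.
- Precursor design: a free 1,3-dicarbonyl would chelate SnCl4, pull it off the chiral ligand and open a racemic pathway, and it could also end the cascade through oxygen. Keto ester 4 is therefore cyclized as its Z O-TBS enol ether 6, which has the same skeleton.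
- Assumption: the (R)-configured acid is taken to give the (5S,10S) series, by analogy with homofarnesyl chains; if the sense proves opposite, the (S)-ligand is used.
- Compound 7 is drawn as the enol; it equilibrates with the keto tautomer, which is irrelevant for step 4.

Step 1
Reactants: 1 methyl acetoacetate; 2 geranyl bromide
Product: 4 methyl (6E)-7,11-dimethyl-3-oxododeca-6,10-dienoate, via acetoacetate dianion 3 (not isolated)
Conditions: NaH, THF, 0 °C; n-BuLi, 0 °C; then 2, 0 °C → rt; cold dilute aq. HCl quench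
Reagents that add atoms: none
Why: γ-Alkylation of the acetoacetate dianion, in which the terminal carbanion (the more basic and more nucleophilic site) displaces the primary allylic bromide by SN2 and leaves the E-alkene untouched.

Step 2
Reactants: 4 methyl (6E)-7,11-dimethyl-3-oxododeca-6,10-dienoate
Product: 6 methyl (2Z,6E)-3-[(tert-butyldimethylsilyl)oxy]-7,11-dimethyldodeca-2,6,10-trienoate, via sodium enolate 5 (not isolated)
Conditions: NaH, THF, 0 °C; TBSCl, 0 °C → rt
Reagents that add atoms: tert-butyldimethylsilyl chloride, CC(C)(C)[Si](C)(C)Cl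
Why: O-Silylation of the chelated sodium enolate of a β-keto ester should give the Z silyl enol ether, which fixes the terminator as an enol and removes the chelating 1,3-dicarbonyl.

Step 3
Reactants: 6 methyl (2Z,6E)-3-[(tert-butyldimethylsilyl)oxy]-7,11-dimethyldodeca-2,6,10-trienoate
Product: 7 methyl (4aS,8aS)-2-hydroxy-5,5,8a-trimethyl-3,4,4a,5,6,7,8,8a-octahydronaphthalene-1-carboxylate (enol tautomer of the bicyclic β-keto ester)
Conditions: (R)-2-(2-fluorobenzyloxy)-2'-hydroxy-1,1'-binaphthyl (2 equiv), SnCl4 (2 equiv), toluene, −78 °C; then 1 M aq. HCl, THF, rt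
Reagents that add atoms: none
Why: Proposed new method: the tin-activated phenolic proton of the chiral acid is delivered to C3 of the terminal trisubstituted alkene while the 6E alkene attacks the developing C4 cation through a chair, closing ring A by a 6-endo-trig cation–olefin addition (C4–C5); the tertiary C10 cation is then captured by the enol ether carbon in a second chair, closing ring B by a 6-endo-trig (enol-endo) C-alkylation (C9–C10), and chloride strips the silyl group from the silyloxocarbenium ion. The closest known reaction types are the SnCl4-promoted bicyclization of free keto ester 4 to racemic 7, the protonative enantioselective cyclization of geranyl and homofarnesyl chains bearing arene or silyl ether terminators with this BINOL ether–SnCl4 acid, and silyl enol ether terminators in Lewis-acid epoxy-polyene cyclizations. C5 is set by the enantioface of the internal alkene that the chiral proton donor selects in the concerted protonation–first closure; C10 follows from C5 because C4 and C9 add anti across the E alkene in the chair–chair fold, which makes H-5 and CH3-10 trans. The step needs protonation of the terminal alkene ahead of the enol ether and C- rather than O-capture of the C10 cation; both are secured by the ester-conjugated O-silyl enol, whose carbon is far less basic than that of a simple silyl enol ether and whose oxygen is blocked and cannot chelate tin away from the chiral ligand.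

Step 4
Reactants: 7 methyl (4aS,8aS)-2-hydroxy-5,5,8a-trimethyl-3,4,4a,5,6,7,8,8a-octahydronaphthalene-1-carboxylate
Product: 8 methyl (4aS,8aS)-5,5,8a-trimethyl-2-{[(trifluoromethyl)sulfonyl]oxy}-3,4,4a,5,6,7,8,8a-octahydronaphthalene-1-carboxylate
Conditions: Tf2O, iPr2NEt, CH2Cl2, −78 → 0 °C
Reagents that add atoms: trifluoromethanesulfonic anhydride, O=S(=O)(OS(=O)(=O)C(F)(F)F)C(F)(F)F
Why: Enol triflate formation from a cyclic β-keto ester, in which only the C8 enol oxygen reacts and C5 and C10 are not involved.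

Step 5
Reactants: 8 methyl (4aS,8aS)-5,5,8a-trimethyl-2-{[(trifluoromethyl)sulfonyl]oxy}-3,4,4a,5,6,7,8,8a-octahydronaphthalene-1-carboxylate
Product: 9 methyl (4aS,8aS)-2,5,5,8a-tetramethyl-3,4,4a,5,6,7,8,8a-octahydronaphthalene-1-carboxylate
Conditions: Me2CuLi (from MeLi and CuI), THF, −20 → 0 °C
Reagents that add atoms: methyllithium, [Li]C (used as lithium dimethylcuprate, [Li+].C[Cu-]C)
Why: Cuprate cross-coupling of a β-keto ester enol triflate (addition–elimination at C8) installs the C8 methyl and fixes the C8=C9 position, and the hindered tetrasubstituted enoate should resist further conjugate addition.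

Step 6
Reactants: 9 methyl (4aS,8aS)-2,5,5,8a-tetramethyl-3,4,4a,5,6,7,8,8a-octahydronaphthalene-1-carboxylate
Product: 10 Dec-methanol, [(4aS,8aS)-2,5,5,8a-tetramethyl-3,4,4a,5,6,7,8,8a-octahydronaphthalen-1-yl]methanol
Conditions: iBu2AlH (3 equiv), CH2Cl2, −78 → 0 °C; aq. potassium sodium tartrate
Reagents that add atoms: none
Why: Hydride reduction of the conjugated ester gives the C11 allylic alcohol by 1,2-reduction, the tetrasubstituted alkene being inert to the aluminium hydride.

Step 7
Reactants: 10 Dec-methanol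
Product: 11 Dec-carbaldehyde, (4aS,8aS)-2,5,5,8a-tetramethyl-3,4,4a,5,6,7,8,8a-octahydronaphthalene-1-carbaldehyde
Conditions: MnO2, CH2Cl2, rt
Reagents that add atoms: none
Why: MnO2 oxidation of an allylic alcohol should stop at the conjugated aldehyde under neutral conditions that do not ionize the allylic position.

Step 8
Reactants: 11 Dec-carbaldehyde
Product: 12 Dec-ethene, (4aS,8aS)-1-ethenyl-2,5,5,8a-tetramethyl-3,4,4a,5,6,7,8,8a-octahydronaphthalene
Conditions: Ph3PCH3Br, KOtBu, THF, 0 °C → rt
Reagents that add atoms: methyltriphenylphosphonium bromide, C[P+](c1ccccc1)(c1ccccc1)c1ccccc1.[Br-]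
Why: Wittig methylenation with the small unstabilized ylide adds C12 to an aldehyde that has no α-hydrogen and so cannot enolize despite its hindrance.

Step 9
Reactants: 13 but-2-yne-1,4-diol
Product: 14 4-[(tert-butyldimethylsilyl)oxy]but-2-yn-1-ol
Conditions: 13 (3 equiv), TBSCl (1 equiv), imidazole, THF/DMF, 0 °C → rt
Reagents that add atoms: tert-butyldimethylsilyl chloride, CC(C)(C)[Si](C)(C)Cl
Why: Statistical monosilylation of a symmetrical diol, with the diol in excess to suppress the bis-ether.

Step 10
Reactants: 14 4-[(tert-butyldimethylsilyl)oxy]but-2-yn-1-ol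
Product: 16 (2Z)-4-[(tert-butyldimethylsilyl)oxy]-3-iodobut-2-en-1-ol, via cyclic vinylalanate 15 (not isolated)
Conditions: NaAlH2(OCH2CH2OMe)2, THF, 0 °C → rt; then iodine, −78 °C; aq. potassium sodium tartrate
Reagents that add atoms: iodine, [I][I]
Why: Hydroxyl-directed trans-hydroalumination of the propargylic alcohol followed by iodinolysis with retention gives the Z vinyl iodide, with iodine on the carbon remote from the free hydroxyl.

Step 11
Reactants: 12 Dec-ethene; 16 (2Z)-4-[(tert-butyldimethylsilyl)oxy]-3-iodobut-2-en-1-ol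
Product: 18 (2E)-3-{[(tert-butyldimethylsilyl)oxy]methyl}-5-Dec-pent-2-en-1-ol, via B-alkyl borane 17 (not isolated)
Conditions: 9-BBN, THF, 0 °C → rt; then 16, PdCl2(dppf) (5 mol %), AsPh3, Cs2CO3, DMF/H2O, rt
Reagents that add atoms: none
Why: 9-BBN hydroboration occurs only at the terminal carbon of the monosubstituted vinyl group, and the B-alkyl Suzuki–Miyaura coupling forms C12–C13 with retention of the iodide geometry, so that C12 ends cis to C15.

Step 12
Reactants: 18 (2E)-3-{[(tert-butyldimethylsilyl)oxy]methyl}-5-Dec-pent-2-en-1-ol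
Product: 19 (2E)-3-{[(tert-butyldimethylsilyl)oxy]methyl}-5-Dec-pent-2-enal
Conditions: MnO2, CH2Cl2, rt
Reagents that add atoms: none
Why: MnO2 oxidation of the primary allylic alcohol to the enal under neutral conditions that leave the silyl ether and the C13=C14 geometry intact.

Step 13
Reactants: 19 (2E)-3-{[(tert-butyldimethylsilyl)oxy]methyl}-5-Dec-pent-2-enal
Product: 20 tert-butyldimethyl{[(2E)-2-(2-Dec-ethyl)pent-2-en-4-yn-1-yl]oxy}silane
Conditions: Me3SiCHN2, LiN(iPr)2, THF, −78 °C; then 19, −78 °C → rt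
Reagents that add atoms: trimethylsilyldiazomethane, C[Si](C)(C)C=[N+]=[N-]
Why: Colvin rearrangement, in which 1,2-addition of the lithiated silyldiazomethane, Peterson-type loss of silanolate and a 1,2-hydride shift of the alkylidene carbene turn the aldehyde into the terminal alkyne (C16) without touching the C13=C14 geometry.

Step 14
Reactants: 21 but-2-ynoic acid
Product: 22 (2Z)-3-iodobut-2-enoic acid
Conditions: NaI, AcOH, 115 °C
Reagents that add atoms: sodium iodide, [Na+].[I-]
Why: Anti hydroiodination of the ynoic acid (conjugate addition of iodide, then protonation trans to it) gives the Z β-iodo acid.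

Step 15
Reactants: 20 tert-butyldimethyl{[(2E)-2-(2-Dec-ethyl)pent-2-en-4-yn-1-yl]oxy}silane; 22 (2Z)-3-iodobut-2-enoic acid
Product: 24 (5Z)-5-[(2E)-3-{[(tert-butyldimethylsilyl)oxy]methyl}-5-Dec-pent-2-en-1-ylidene]-4-methylfuran-2(5H)-one, via enynoic acid 23 (not isolated)
Conditions: PdCl2(PPh3)2 (5 mol %), CuI (10 mol %), Et3N, MeCN, rt, dark
Reagents that add atoms: none
Why: Tandem Sonogashira coupling and 5-exo-dig lactonization of the Z-enynoic acid, in which anti addition of the carboxylate oxygen and hydrogen across the alkyne places O and C14 on the same side and so gives the Z exocyclic alkene.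

Step 16
Reactants: 24 (5Z)-5-[(2E)-3-{[(tert-butyldimethylsilyl)oxy]methyl}-5-Dec-pent-2-en-1-ylidene]-4-methylfuran-2(5H)-one
Product: 25 (5Z)-5-[(2E)-3-(hydroxymethyl)-5-Dec-pent-2-en-1-ylidene]-4-methylfuran-2(5H)-one (CNP0288110.2)
Conditions: HF·pyridine, pyridine, THF, 0 °C → rt
Reagents that add atoms: none
Why: Fluoride-mediated cleavage of the primary silyl ether under mildly acidic buffered conditions that spare the base-sensitive alkylidene butenolide and the tetrasubstituted alkene.

Compound list
1 | methyl acetoacetate | COC(=O)CC(C)=O | starting material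
2 | geranyl bromide, (2E)-1-bromo-3,7-dimethylocta-2,6-diene | CC(C)=CCC/C(C)=C/CBr | starting material
3 | sodium lithium dianion of methyl acetoacetate | [Na+].[Li+].[CH2-]C(=O)[CH-]C(=O)OC | intermediate
4 | methyl (6E)-7,11-dimethyl-3-oxododeca-6,10-dienoate | COC(=O)CC(=O)CC/C=C(\C)CCC=C(C)C | intermediate
5 | sodium (2Z,6E)-enolate of 4 | [Na+].COC(=O)/C=C(\[O-])CC/C=C(\C)CCC=C(C)C | intermediate
6 | methyl (2Z,6E)-3-[(tert-butyldimethylsilyl)oxy]-7,11-dimethyldodeca-2,6,10-trienoate | COC(=O)/C=C(\O[Si](C)(C)C(C)(C)C)CC/C=C(\C)CCC=C(C)C | intermediate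
7 | methyl (4aS,8aS)-2-hydroxy-5,5,8a-trimethyl-3,4,4a,5,6,7,8,8a-octahydronaphthalene-1-carboxylate | COC(=O)C1=C(O)CC[C@H]2C(C)(C)CCC[C@]12C | intermediate
8 | methyl (4aS,8aS)-5,5,8a-trimethyl-2-{[(trifluoromethyl)sulfonyl]oxy}-3,4,4a,5,6,7,8,8a-octahydronaphthalene-1-carboxylate | COC(=O)C1=C(OS(=O)(=O)C(F)(F)F)CC[C@H]2C(C)(C)CCC[C@]12C | intermediate
9 | methyl (4aS,8aS)-2,5,5,8a-tetramethyl-3,4,4a,5,6,7,8,8a-octahydronaphthalene-1-carboxylate | COC(=O)C1=C(C)CC[C@H]2C(C)(C)CCC[C@]12C | intermediate
10 | [(4aS,8aS)-2,5,5,8a-tetramethyl-3,4,4a,5,6,7,8,8a-octahydronaphthalen-1-yl]methanol | OCC1=C(C)CC[C@H]2C(C)(C)CCC[C@]12C | intermediate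
11 | (4aS,8aS)-2,5,5,8a-tetramethyl-3,4,4a,5,6,7,8,8a-octahydronaphthalene-1-carbaldehyde | O=CC1=C(C)CC[C@H]2C(C)(C)CCC[C@]12C | intermediate
12 | (4aS,8aS)-1-ethenyl-2,5,5,8a-tetramethyl-3,4,4a,5,6,7,8,8a-octahydronaphthalene | C=CC1=C(C)CC[C@H]2C(C)(C)CCC[C@]12C | intermediate
13 | but-2-yne-1,4-diol | OCC#CCO | starting material
14 | 4-[(tert-butyldimethylsilyl)oxy]but-2-yn-1-ol | OCC#CCO[Si](C)(C)C(C)(C)C | intermediate
15 | sodium cyclic vinylalanate (2,2-bis(2-methoxyethoxy)-3-{[(tert-butyldimethylsilyl)oxy]methyl}-2,5-dihydro-1,2-oxaaluminol-2-uide) | [Na+].COCCO[Al-]1(OCCOC)OCC=C1CO[Si](C)(C)C(C)(C)C | intermediate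
16 | (2Z)-4-[(tert-butyldimethylsilyl)oxy]-3-iodobut-2-en-1-ol | OC/C=C(\I)CO[Si](C)(C)C(C)(C)C | intermediate
17 | 9-(2-Dec-ethyl)-9-borabicyclo[3.3.1]nonane | C(CC1=C(C)CC[C@H]2C(C)(C)CCC[C@]12C)B1C2CCCC1CCC2 | intermediate
18 | (2E)-3-{[(tert-butyldimethylsilyl)oxy]methyl}-5-Dec-pent-2-en-1-ol | OC/C=C(\CCC1=C(C)CC[C@H]2C(C)(C)CCC[C@]12C)CO[Si](C)(C)C(C)(C)C | intermediate
19 | (2E)-3-{[(tert-butyldimethylsilyl)oxy]methyl}-5-Dec-pent-2-enal | O=C/C=C(\CCC1=C(C)CC[C@H]2C(C)(C)CCC[C@]12C)CO[Si](C)(C)C(C)(C)C | intermediate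
20 | tert-butyldimethyl{[(2E)-2-(2-Dec-ethyl)pent-2-en-4-yn-1-yl]oxy}silane | C#C/C=C(\CCC1=C(C)CC[C@H]2C(C)(C)CCC[C@]12C)CO[Si](C)(C)C(C)(C)C | intermediate
21 | but-2-ynoic acid | CC#CC(=O)O | starting material
22 | (2Z)-3-iodobut-2-enoic acid | C/C(I)=C/C(=O)O | intermediate
23 | (2Z,6E)-7-{[(tert-butyldimethylsilyl)oxy]methyl}-3-methyl-9-Dec-nona-2,6-dien-4-ynoic acid (present as its triethylammonium salt) | OC(=O)/C=C(/C)C#C/C=C(\CCC1=C(C)CC[C@H]2C(C)(C)CCC[C@]12C)CO[Si](C)(C)C(C)(C)C | intermediate
24 | (5Z)-5-[(2E)-3-{[(tert-butyldimethylsilyl)oxy]methyl}-5-Dec-pent-2-en-1-ylidene]-4-methylfuran-2(5H)-one | CC1=CC(=O)O/C1=C\C=C(\CO[Si](C)(C)C(C)(C)C)CCC1=C(C)CC[C@H]2C(C)(C)CCC[C@]12C | intermediate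
25 | (5Z)-5-[(2E)-3-(hydroxymethyl)-5-[(4aS,8aS)-2,5,5,8a-tetramethyl-3,4,4a,5,6,7,8,8a-octahydronaphthalen-1-yl]pent-2-en-1-ylidene]-4-methylfuran-2(5H)-one | CC1=CC(=O)O/C1=C\C=C(\CO)CCC1=C(C)CC[C@H]2C(C)(C)CCC[C@]12C | target

Total step count: 16.
Longest linear sequence: 13 steps (steps 1–8, 11–13, 15 and 16); steps 9, 10 and 14 prepare the two side fragments.

Steps most likely to fail

1. Step 3 (proposed new method). The enol ether may be protonated or stannylated ahead of the terminal alkene, or tin may migrate from the chiral ligand to the product. Either would cause poor enantioface selectivity or a cascade that stops after ring A. The fallback sets out from 4 and returns at 7 using known chemistry. Keto ester 4 is cyclized with SnCl4 alone (CH2Cl2, 0 °C → rt), the established racemic form of this bicyclization, to racemic methyl (4aS*,8aS*)-2-hydroxy-5,5,8a-trimethyl-3,4,4a,5,6,7,8,8a-octahydronaphthalene-1-carboxylate F1. F1 is condensed with (R)-1-phenylethylamine (cat. TsOH, toluene, azeotropic removal of water) to two diastereomeric enamino esters, which are separated by crystallization or chromatography. The diastereomer methyl (4aS,8aS)-5,5,8a-trimethyl-2-{[(1R)-1-phenylethyl]amino}-3,4,4a,5,6,7,8,8a-octahydronaphthalene-1-carboxylate F2 is hydrolysed (aq. HCl, THF) to 7. This resolution costs half of the material.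

2. Step 15. Competing 6-endo-dig closure to a 2-pyranone, oxidative alkyne dimerization, or erosion of the exocyclic alkene geometry may occur. The fallback sets out from enal 19 and returns at 24, replacing steps 13 and 15. 4-Methylfuran-2(5H)-one is O-silylated (TBSOTf, Et3N, CH2Cl2, 0 °C) to tert-butyldimethyl[(4-methylfuran-2-yl)oxy]silane F3. Vinylogous Mukaiyama aldol addition of F3 to 19 (BF3·OEt2, CH2Cl2, −78 °C) should give 5-[(2E)-3-{[(tert-butyldimethylsilyl)oxy]methyl}-1-hydroxy-5-Dec-pent-2-en-1-yl]-4-methylfuran-2(5H)-one F4 as a diastereomer mixture, which is of no consequence. Mesylation (MsCl, Et3N, CH2Cl2, −20 °C) to the methanesulfonate of F4, F5, and E1cB elimination with DBU should give 24, the Z isomer being favoured by allylic strain with the ring methyl.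

3. Step 13. The lithiated diazo reagent may deprotonate the enal at its γ-position, scrambling the C13=C14 geometry, or add in a conjugate sense. The fallback sets out from 19 and returns at 20 by a Corey–Fuchs sequence. CBr4 and PPh3 with Et3N as buffer (CH2Cl2, 0 °C) convert 19 into {[(2E)-5,5-dibromo-2-(2-Dec-ethyl)penta-2,4-dien-1-yl]oxy}(tert-butyl)dimethylsilane F6. Treatment of F6 with n-BuLi (2.2 equiv, THF, −78 °C; then H2O) should give 20 by Fritsch–Buttenberg–Wiechell rearrangement.

Further compounds
F1 | step 3 | racemic methyl (4aS*,8aS*)-2-hydroxy-5,5,8a-trimethyl-3,4,4a,5,6,7,8,8a-octahydronaphthalene-1-carboxylate (1:1 mixture of both enantiomers) | COC(=O)C1=C(O)CC[C@H]2C(C)(C)CCC[C@]12C.COC(=O)C1=C(O)CC[C@@H]2C(C)(C)CCC[C@@]12C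
F2 | step 3 | methyl (4aS,8aS)-5,5,8a-trimethyl-2-{[(1R)-1-phenylethyl]amino}-3,4,4a,5,6,7,8,8a-octahydronaphthalene-1-carboxylate | COC(=O)C1=C(N[C@H](C)c2ccccc2)CC[C@H]2C(C)(C)CCC[C@]12C
F3 | step 15 | tert-butyldimethyl[(4-methylfuran-2-yl)oxy]silane | Cc1coc(O[Si](C)(C)C(C)(C)C)c1
F4 | step 15 | 5-[(2E)-3-{[(tert-butyldimethylsilyl)oxy]methyl}-1-hydroxy-5-Dec-pent-2-en-1-yl]-4-methylfuran-2(5H)-one (mixture at the two new centres) | CC1=CC(=O)OC1C(O)/C=C(\CCC1=C(C)CC[C@H]2C(C)(C)CCC[C@]12C)CO[Si](C)(C)C(C)(C)C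
F5 | step 15 | methanesulfonate of F4 | CC1=CC(=O)OC1C(OS(C)(=O)=O)/C=C(\CCC1=C(C)CC[C@H]2C(C)(C)CCC[C@]12C)CO[Si](C)(C)C(C)(C)C
F6 | step 13 | {[(2E)-5,5-dibromo-2-(2-Dec-ethyl)penta-2,4-dien-1-yl]oxy}(tert-butyl)dimethylsilane | BrC(Br)=C/C=C(\CCC1=C(C)CC[C@H]2C(C)(C)CCC[C@]12C)CO[Si](C)(C)C(C)(C)C
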